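The numbers in the tables stem from a simulated flask on assumed constants; scatter was added.

In the first 10.0 s of Saturday's run the electrophile loses 14.3% of its charge and 13.9% appears as target, one for one within the scatter. Free base shows no effect beyond the scatter: Saturday's run at 0.94 M and Friday's at 2.7 M read 50.5% and 50.2% of electrophile at 120 s.

| flask | electrophile | nucleophile | free base | remark | time |
|---|---|---|---|---|---|
| Saturday's | 1 M | 1.2 M | 0.94 M | run made earlier |  |
| Sunday's | 1 M | 1.2 M | 1.6 M | run made earlier |  |
| Friday's | 1 M | 1.2 M | 2.7 M | run made earlier |  |
| south-west | 1.0 M | 1.20 M | 1.20 M |  | 2.5 min |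
| north-west | 1.0 M | 1.20 M | 2.40 M |  | 2.5 min |

| run | time / s | electrophile / % | target / % |
|---|---|---|---|
| Saturday's | 10.0 | 85.7 | 13.9 |
| Saturday's | 15.0 | 80.6 | 18.2 |
| Saturday's | 30.0 | 70.1 | 29.2 |
| Saturday's | 60.0 | 59.4 | 38.5 |
| Saturday's | 120 | 50.5 | 46.8 |
| Sunday's | 20.0 | 77.8 | 23.3 |
| Sunday's | 40.0 | 66.6 | 33.4 |
| Sunday's | 60.0 | 60.8 | 38.9 |
| Sunday's | 80.0 | 55.7 | 42.9 |
| Sunday's | 120 | 50.6 | 46.7 |
| Friday's | 10.0 | 86.1 | 14.2 |
| Friday's | 15.0 | 81.5 | 17.8 |
| Friday's | 30.0 | 70.4 | 28.7 |
| Friday's | 60.0 | 60.5 | 38.5 |
| Friday's | 120 | 50.2 | 47.0 |

(scatter of a reading: 0.5 percentage points)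

- a reading or a percentage of target counts all its forms, free or not

1. part of the electrophile that has reacted at the end, south-west
2. part of the electrophile that has reacted at the end, north-west
3. what raising the concentration of free base from its lowest to its highest value here does to the part of the electrophile that has reacted (changes below 5 percentage points count as none) (no change / it falls / it rises)

In the middle of Saturday's run the curve brakes hard: from 60.0 s to 120 s the electrophile falls by 8.9 percentage points, less than the 14.3% of the first 10.0 s, although 50.5% of it still stands at the later time.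

The working reading here is that each electrophile reacted costs two nucleophile, one becoming target and one taking up the acid set free, which would make nucleophile the limiting reagent. Counting no acid on the free base, this gives the ceiling of conversion, c(nucleophile) divided by two c(electrophile), 60.0%.

Towards the end the gap to the ceiling is what shrinks. With c(electrophile) taken as roughly steady, the rate is pseudo-first-order in the gap, and the gap decays exponentially. Saturday's readings put the gap at 19.4% at 60.0 s and 10.5% at 120 s, which reads as a half-life of about 67.7 s. Carried on to 2.5 min, this gives 52.3% reacted, in south-west and north-west alike.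

The forecast gives 52% and 52%, no change, on the grounds that “All three runs give the same curve within scatter”.

The simulation gives 51.8% for south-west and 52.1% for north-west, a change of 0.33 points, so no change.

    electrophile + nucleophile ⇌ acid set free + target (K = 0.480, k = 0.0150 M⁻¹ s⁻¹)
    nucleophile + acid set free ⇌ protonated nucleophile, settled at all times (K = 300 M⁻¹)
    acid set free + free base ⇌ salt of the base, settled at all times (K = 1.00 M⁻¹)
    target ⇌ isomer of the product (K = 20.0, k = 9.00 × 10⁻⁴ s⁻¹)
    nucleophile + target ⇌ idle adduct, settled at all times (K = 1.70 M⁻¹)

In north-west, over the 2.50 min, free nucleophile fell to 10.0% of its charge while the acid set free stood mostly as protonated nucleophile, 0.476 M against 0.0313 M of salt of the base, with 98.7% of the free base still free and 3.61% of the electrophile charged standing as isomer of the product. Left to 25.0 min, north-west reaches 62.9%, above the ceiling of 60.0%, with 0.0840 M of salt of the base standing. The neighbour of north-west charged with 0.48 M of nucleophile has a ceiling of 24.0% and gives 24.2% at 2.50 min.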